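**Retrosynthetic overview**

1. No ring is built: the furan ring of 3,4-dibromofuran 1 is kept throughout and becomes the butenolide ring in the last step.
2. C3–C1′ bond: Br/Li exchange on 1 and acylation by Weinreb amide 2 (through lithiofuran 3) give ketone 4; asymmetric transfer hydrogenation then sets the (R) carbinol in alcohol 5.
3. C5–CH3 bond: lithiation of 5 next to bromine (dilithio species 6) and methylation give methylfuran 7, which holds the full carbon skeleton.
4. Key C–O disconnection: the lactone C2=O and the hemiketal C5–OH of hydroxybutenolide 9 come from singlet oxygen on the furan of 7 through endoperoxide 8; there is only one bridgehead H, so only one regiochemistry.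
5. C=CHI: loss of water from 9 to methylidene lactone 10 and C-iodination in the same flask give target 11 with (Z) geometry.

Assumption: the target is taken exactly as drawn, (R) at the carbinol and (Z) at the iodomethylidene, and common reagents (n-BuLi, LiN(i-Pr)2 solution, iodomethane, N-iodosuccinimide, the ruthenium catalyst) are bought.

**Route**

Step 1
Reactants: 1 3,4-dibromofuran; 2 N-methoxy-N-methylbutanamide
Product: 4 1-(4-bromofuran-3-yl)butan-1-one, via 3-bromo-4-lithiofuran 3 (not isolated)
Conditions: n-BuLi (1.0 equiv), Et2O, −78 °C, 30 min; then 2, −78 → −20 °C; H2O quench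
Reagents that add atoms: none
Why: Halogen–lithium exchange on one of the two equivalent C–Br bonds gives a 3-lithiofuran that is stable at −78 °C, and the Weinreb ketone synthesis stops at the ketone because the N-methoxy amide adduct does not collapse before the quench; no stereocentre is formed.

Step 2
Reactants: 4 1-(4-bromofuran-3-yl)butan-1-one
Product: 5 (1R)-1-(4-bromofuran-3-yl)butan-1-ol
Conditions: RuCl[(R,R)-TsDPEN](p-cymene) (1 mol %), HCO2H/Et3N (5:2), 30 °C
Reagents that add atoms: none
Why: Noyori–Ikariya asymmetric transfer hydrogenation: the (R,R)-TsDPEN ruthenium hydride reduces aryl alkyl ketones through the six-membered N–H/Ru–H transition state that places the heteroaryl group next to the p-cymene ring, which gives the (R)-carbinol here (mirror image of the (S,S)-catalyst/(S)-1-arylalkanol pairing), and the aryl bromide is inert.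

Step 3
Reactants: 5 (1R)-1-(4-bromofuran-3-yl)butan-1-ol
Product: 7 (1R)-1-(4-bromo-5-methylfuran-3-yl)butan-1-ol, via dilithiated furyl alkoxide 6 (not isolated)
Conditions: LiN(i-Pr)2 (2.2 equiv, bought solution), THF, −78 °C; then CH3I (1.1 equiv), −78 °C; H2O quench
Reagents that add atoms: iodomethane, CI
Why: Halogen-guided deprotonation (as in the lithiation of 3-bromofuran): the first equivalent of amide base forms the alkoxide, the second removes the ring α-proton flanked by oxygen and C–Br, and the 2-furyllithium is C-methylated at −78 °C faster than the alkoxide is O-methylated; the (R) centre is not involved.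

Step 4
Reactants: 7 (1R)-1-(4-bromo-5-methylfuran-3-yl)butan-1-ol
Product: 11 4-bromo-3-[(1R)-1-hydroxybutyl]-5-[(Z)-iodomethylidene]furan-2(5H)-one, via furan endoperoxide 8 (not isolated), via hydroxybutenolide 9 (not isolated), via methylidene lactone 10 (not isolated)
Conditions: O2, tetraphenylporphyrin (cat.), visible light, i-Pr2NEt (1.2 equiv), CH2Cl2, −78 °C; then CF3CO2H (excess), N-iodosuccinimide (1.2 equiv), 0 → 25 °C, dark; aqueous work-up
Reagents that add atoms: dioxygen, O=O; N-iodosuccinimide, O=C1CCC(=O)N1I
Why: Proposed new method: singlet oxygen adds [4+2] across the furan to endoperoxide 8, whose only bridgehead C–H (old furan C2, next to the carbinol-bearing carbon) is removed by the amine (Kornblum–DeLaMare) to give the lactone C=O and hemiketal 9 with one possible regiochemistry; in CF3CO2H the hemiketal ionises or ring-opens and loses water to the exocyclic enol lactone 10, electrophilic iodine from N-iodosuccinimide attacks its CH2 terminus, and loss of a proton from the resulting acyloxocarbenium ion gives the conjugated iodomethylidene lactone, (Z) because iodine sits syn to the ring oxygen and away from the C4 bromine and E/Z can equilibrate under acid; the closest known reactions are the photooxygenation of 2-alkylfurans to 5-hydroxybutenolides, the H2SO4 cyclodehydration of 5-bromolevulinic acids to bromomethylidene furanones and the halogenation–dehydrohalogenation of 5-methylidene furanones, while the one-flask furan to (Z)-5-(iodomethylidene)butenolide conversion with a free carbinol is new; C1′ is not touched.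

**Compound list**

1 | 3,4-dibromofuran | Brc1cocc1Br | starting material
2 | N-methoxy-N-methylbutanamide | CCCC(=O)N(C)OC | starting material
3 | 3-bromo-4-lithiofuran | [Li]c1cocc1Br | intermediate
4 | 1-(4-bromofuran-3-yl)butan-1-one | CCCC(=O)c1cocc1Br | intermediate
5 | (1R)-1-(4-bromofuran-3-yl)butan-1-ol | CCC[C@@H](O)c1cocc1Br | intermediate
6 | lithium (1R)-1-(4-bromo-5-lithiofuran-3-yl)butan-1-olate | CCC[C@@H](O[Li])c1coc([Li])c1Br | intermediate
7 | (1R)-1-(4-bromo-5-methylfuran-3-yl)butan-1-ol | CCC[C@@H](O)c1coc(C)c1Br | intermediate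
8 | (1R)-1-(6-bromo-1-methyl-2,3,7-trioxabicyclo[2.2.1]hept-5-en-5-yl)butan-1-ol (bridgehead diastereomers) | CCC[C@@H](O)C1=C(Br)C2(C)OOC1O2 | intermediate
9 | 4-bromo-5-hydroxy-3-[(1R)-1-hydroxybutyl]-5-methylfuran-2(5H)-one (C5 epimers) | CCC[C@@H](O)C1=C(Br)C(C)(O)OC1=O | intermediate
10 | 4-bromo-3-[(1R)-1-hydroxybutyl]-5-methylidenefuran-2(5H)-one | CCC[C@@H](O)C1=C(Br)C(=C)OC1=O | intermediate
11 | 4-bromo-3-[(1R)-1-hydroxybutyl]-5-[(Z)-iodomethylidene]furan-2(5H)-one | CCC[C@@H](O)C1=C(Br)/C(=C/I)OC1=O | target

**Step count**

Total steps: 4. Longest linear sequence: 4 steps (1 → 4 → 5 → 7 → 11).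

**Steps most likely to fail, with fallbacks**

Step 2 (enantiopurity of the carbinol; the ortho-bromo heteroaryl propyl ketone may give lower ee than simple aryl methyl ketones). The fallback sets out from 4 and replaces asymmetric reduction by resolution. NaBH4 in MeOH gives racemic 1-(4-bromofuran-3-yl)butan-1-ol F1. Burkholderia cepacia lipase and vinyl acetate in MTBE acylate the (R)-enantiomer (Kazlauskas rule, furyl large and propyl medium) to (1R)-1-(4-bromofuran-3-yl)butyl acetate F2 and leave (1S)-1-(4-bromofuran-3-yl)butan-1-ol F3, which can be oxidised back to 4 with MnO2 and recycled. K2CO3 in MeOH cleaves F2 and the route is rejoined at 5.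

Step 3 (site of ring lithiation next to a lithium alkoxide, and C- versus O-methylation). The fallback sets out from 1 and reverses the order of the two C–C bond formations so that no alkoxide is present. LiN(i-Pr)2 at −78 °C followed by CH3I gives 3,4-dibromo-2-methylfuran F4 (deprotonation next to bromine, the known site). n-BuLi then exchanges the bromine remote from the methyl group, and 2 acylates the lithiofuran to 1-(4-bromo-5-methylfuran-3-yl)butan-1-one F5. The transfer hydrogenation of step 2 applied to F5 rejoins the route at 7.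

Step 4 (the proposed new step; the hemiketal may not ionise in CF3CO2H, the free alcohol may interfere, or iodination may stop at the 5-hydroxy-5-(iodomethyl) stage). The fallback sets out from 7 and uses known chemistry in separate, isolated stages.
- TBDPSCl and imidazole give tert-butyl{[(1R)-1-(4-bromo-5-methylfuran-3-yl)butyl]oxy}diphenylsilane F6.
- The same photooxygenation with i-Pr2NEt, stopped after the first stage, gives 4-bromo-3-{(1R)-1-[(tert-butyldiphenylsilyl)oxy]butyl}-5-hydroxy-5-methylfuran-2(5H)-one F7.
- P2O5 in CH2Cl2 (the classical dehydration of 5-hydroxy-5-methylfuranones) gives 4-bromo-3-{(1R)-1-[(tert-butyldiphenylsilyl)oxy]butyl}-5-methylidenefuran-2(5H)-one F8.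
- ICl at −78 °C adds across the exocyclic alkene to 4-bromo-3-{(1R)-1-[(tert-butyldiphenylsilyl)oxy]butyl}-5-chloro-5-(iodomethyl)furan-2(5H)-one F9.
- Et3N removes HCl from F9 to give 4-bromo-3-{(1R)-1-[(tert-butyldiphenylsilyl)oxy]butyl}-5-[(Z)-iodomethylidene]furan-2(5H)-one F10; this is the iodine counterpart of the bromine addition/dehydrobromination used for bromomethylidene furanones.
- HF·pyridine removes the silyl group and the route is rejoined at 11.

Further compounds
F1 | step 2 | 1-(4-bromofuran-3-yl)butan-1-ol (racemic) | CCCC(O)c1cocc1Br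
F2 | step 2 | (1R)-1-(4-bromofuran-3-yl)butyl acetate | CCC[C@@H](OC(C)=O)c1cocc1Br
F3 | step 2 | (1S)-1-(4-bromofuran-3-yl)butan-1-ol | CCC[C@H](O)c1cocc1Br
F4 | step 3 | 3,4-dibromo-2-methylfuran | Cc1occ(Br)c1Br
F5 | step 3 | 1-(4-bromo-5-methylfuran-3-yl)butan-1-one | CCCC(=O)c1coc(C)c1Br
F6 | step 4 | tert-butyl{[(1R)-1-(4-bromo-5-methylfuran-3-yl)butyl]oxy}diphenylsilane | CCC[C@@H](O[Si](c1ccccc1)(c1ccccc1)C(C)(C)C)c1coc(C)c1Br
F7 | step 4 | 4-bromo-3-{(1R)-1-[(tert-butyldiphenylsilyl)oxy]butyl}-5-hydroxy-5-methylfuran-2(5H)-one | CCC[C@@H](O[Si](c1ccccc1)(c1ccccc1)C(C)(C)C)C1=C(Br)C(C)(O)OC1=O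
F8 | step 4 | 4-bromo-3-{(1R)-1-[(tert-butyldiphenylsilyl)oxy]butyl}-5-methylidenefuran-2(5H)-one | CCC[C@@H](O[Si](c1ccccc1)(c1ccccc1)C(C)(C)C)C1=C(Br)C(=C)OC1=O
F9 | step 4 | 4-bromo-3-{(1R)-1-[(tert-butyldiphenylsilyl)oxy]butyl}-5-chloro-5-(iodomethyl)furan-2(5H)-one | CCC[C@@H](O[Si](c1ccccc1)(c1ccccc1)C(C)(C)C)C1=C(Br)C(Cl)(CI)OC1=O
F10 | step 4 | 4-bromo-3-{(1R)-1-[(tert-butyldiphenylsilyl)oxy]butyl}-5-[(Z)-iodomethylidene]furan-2(5H)-one | CCC[C@@H](O[Si](c1ccccc1)(c1ccccc1)C(C)(C)C)C1=C(Br)/C(=C/I)OC1=O
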